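Counted in millimoles per litre of starting volume, the average chain length is a ratio of two amounts: the D reacted, which ends up as G, over the chains begun, living and dead together.

common to all: D 20 mM (fed, over 12 s); J 0.2 mol%; E 11 µM
- ash: Q 0.057 mM; run made earlier; the fed solution adds 0.25 times the starting volume
- maple: Q 0.099 mM; run made earlier; the fed solution adds 0.25 times the starting volume
- birch: Q 0.19 mM; run made earlier; the fed solution adds 0.25 times the starting volume
- alpha: Q 0.200 mM; the fed solution adds 0.25 times the starting volume; time 4.0 min
- delta: Q 0.0600 mM; the fed solution adds 0.25 times the starting volume; time 4.0 min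

| run | time / min | G / % |
|---|---|---|
| ash | 0.333 | 0 |
| ash | 1.00 | 7 |
| ash | 2.00 | 14 |
| ash | 3.00 | 21 |
| ash | 4.00 | 22 |
| maple | 0.833 | 1 |
| maple | 1.50 | 8 |
| maple | 2.50 | 16 |
| maple | 3.00 | 16 |
| maple | 4.00 | 18 |
| birch | 0.333 | 0 |
| birch | 0.667 | 2 |
| birch | 1.00 | 5 |
| birch | 2.00 | 7 |
| birch | 4.00 | 8 |

(readings scatter by 1.5 percentage points)

- amounts are per litre of the starting volume; all of the dose is in the solution fed
- the average divides the monomer in chains by the number of chains begun, living and dead together
- the earlier runs do not show the number of chains; that part of a forecast is a guess

* which of the two ends with the longer chains by the average number of monomer units in a chain (chains begun, living or dead) ("neither" if they lie within 10%) (alpha / delta / neither)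
* average number of monomer units in a chain (chains begun, living or dead) at the end, alpha
* average number of monomer units in a chain (chains begun, living or dead) at the end, delta

The numerator can be read from the earlier runs. Birch lies closest to alpha in Q and reads 8% of G at 4.00 min, which is 1.60 mM. Ash lies closest to delta in Q and reads 22% at 4.00 min, which is 4.40 mM. Each reading carries a scatter of 1.5 percentage points.

No run shows the denominator, so it is reckoned here from the charges. The charge of J is c(J) = 0.0400 mM, and c(E) = 11 µM is smaller. In ash, G still reads 0% at 0.333 min, and this lag is taken here as E consuming J one for one, with E the limiting reagent of that pair. That leaves 0.0290 mM as the chain count, the J charged less the E charged, and alpha and delta carry the same two charges. This reckoning therefore gives 55.2 units for alpha and 152 for delta, so delta is longer by a factor of 2.75.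

The forecast names delta, with 40 units for alpha and 110 for delta: “Delta should still be clearly longer”.

The simulation gives delta as the longer, with 62.8 units in alpha and 153 in delta.

    D + J → L + G (k = 2.60 L mol⁻¹ s⁻¹)
    D + L → G + L, rate k2*[L]*[D] (k = 92.0 L mol⁻¹ s⁻¹)
    L + Q → Z (k = 150 L mol⁻¹ s⁻¹)
    J + E → X (k = 7400 L mol⁻¹ s⁻¹)

At 4.00 min, E stands at 0.39% of its charge in alpha. Alpha holds 9.11% of G there, more than the birch reading, and over the chain count of 0.0290 mM this gives 62.9 units. A neighbour flask is delta with 0.8 mol% of J, so its chain count is 0.149 mM, and its 80.3% of G gives 108 units. The simulation gives 109.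

(The numbers in the tables are simulated from invented constants; scatter was added.)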